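## Plan

1. Retrosynthesis: remove the C8 acetate, cut O2–C3 (6-endo closure of ring A onto an alkyne), C3–C1' (Sonogashira) and C3–C4 (one-carbon homologation of a C4 lactol). What remains is a ring B lactone C4(=O)–O2–C1.
2. Enabling feature: in ring B (C4a, C5, C6, C7, C8, C8a) the oxygens on C7 and C8 are cis to each other and trans to the C8a–C1 bond. This is the imprint of a 7-oxanorbornene whose bridge oxygen ends on C8, so C8–C8a and C4a–C5 are cut as a furan Diels–Alder with a temporary C5–O bond.
3. Forward: ring B closes first (3-methylfuran + menthyloxybutenolide). Then follow exo dihydroxylation, reductive loss of the auxiliary, E1cB bridge opening to C4a=C5, lactol-to-alkyne homologation, coupling of the dienyl iodide, C6 oxidation, closure of ring A and acetylation.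
4. Stereochemistry: C8a comes from attack anti to the (R) menthyl acetal together with endo addition; C8 is the bridge oxygen itself; C7 comes from OsO4 attack on the bridge face; the side-chain centre comes from (S)-2-methylbutan-1-ol; both diene geometries come from E-selective Wittig and Takai olefinations.

Key step: step 3

Assumption: every intermediate is labelled with the isochromene locants of the target (C1, O2, C3, C4, C4a, C5–C8, C8a), so the butenolide carbonyl carbon is C4 and its acetal carbon is C1; the target is read from its SMILES as (7R,8R,8aR) with a (5S) side chain.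

## Route

Step 1
Reactants: 1 furfural
Product: 3 5-hydroxyfuran-2(5H)-one (racemic), via furfural endoperoxide 2 (not isolated)
Conditions: O2, visible light, methylene blue (cat.), MeOH, 20 °C
Reagents that add atoms: oxygen O=O
Why: Sensitised singlet-oxygen [4+2] addition to the furan gives the endoperoxide, which methanol fragments with loss of the formyl carbon as methyl formate to leave the γ-hydroxybutenolide; its C5 centre is equilibrated in the next step, so no control is needed here.

Step 2
Reactants: 3 5-hydroxyfuran-2(5H)-one; 4 (−)-menthol
Product: 6 (5R)-5-(l-menthyloxy)furan-2(5H)-one, via (5S) acetal epimer 5 (not isolated)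
Conditions: camphorsulfonic acid (cat.), toluene, reflux, Dean–Stark; crystallisation from petroleum ether at −20 °C; mother liquor re-equilibrated with the same acid and recrystallised
Reagents that add atoms: none
Why: Acid-catalysed acetalisation of the pseudo-acid with removal of water gives both C5 epimers, which interconvert through the acyloxocarbenium ion, so selective crystallisation of the (5R) isomer should funnel the material into one diastereomer (crystallisation-driven epimerisation).

Step 3
Reactants: 6 (5R)-5-(l-menthyloxy)furan-2(5H)-one; 7 3-methylfuran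
Product: 8 endo oxanorbornene lactone cycloadduct
Conditions: 7 (5 equiv), ZnI2 (0.3 equiv), CH2Cl2, 1.2 GPa, 20 °C, 48 h; pressure released at 0 °C, crude adduct used at once
Reagents that add atoms: none
Why: A concerted, asynchronous normal-electron-demand [4+2] cycloaddition joins furan C2 and C5 to the butenolide double bond; the closest known reaction types are auxiliary-controlled Diels–Alder additions to 5-alkoxybutenolides and ZnI2- or pressure-promoted furan–enoate cycloadditions. Ring B closes in this single intermolecular event as the six-membered carbocycle of a 7-oxabicyclo[2.2.1]heptene, with C8–C8a and C4a–C5 formed suprafacially on both partners and the furan oxygen left as a C5–O–C8 bridge. C8a and C4a are set by approach of the diene to the butenolide face anti to the menthyloxy group on the (R) acetal carbon C1, and C5 and C8 follow from endo stacking of the lactone under the diene, which the Lewis-acid-lowered LUMO (secondary overlap) and the more compact transition state favoured by pressure should secure. The para-type regiochemistry (methyl on C7, next to C8) requires the furan carbon flanking the methyl group, which carries the larger HOMO coefficient, to bond to the β-carbon C8a, where the LUMO coefficient is larger. Pressure and low temperature keep the reversible furan adduct under kinetic control, and immediate dihydroxylation removes the cycloreversion pathway.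

Step 4
Reactants: 8 endo oxanorbornene lactone cycloadduct
Product: 9 exo,exo-6,7-diol
Conditions: OsO4 (2 mol%), N-methylmorpholine N-oxide (1.5 equiv), acetone/H2O (8:1), 0 °C; aq. Na2SO3
Reagents that add atoms: osmium tetroxide O=[Os](=O)(=O)=O; N-methylmorpholine N-oxide C[N+]1([O-])CCOCC1; water O
Why: Catalytic OsO4 syn-dihydroxylation can reach only the exo face (the endo face is closed by the lactone), so both hydroxyls end syn to the oxygen bridge, which places O–C7 cis to the future O–C8 and the methyl group endo.

Step 5
Reactants: 9 exo,exo-6,7-diol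
Product: 10 6,7-acetonide
Conditions: 2-methoxypropene (3 equiv), pyridinium p-toluenesulfonate (5 mol%), CH2Cl2, 0 → 20 °C
Reagents that add atoms: 2-methoxypropene COC(C)=C
Why: Acid-catalysed ketalisation of the cis diol with an enol ether under weak acid, which should leave the acylal-type menthyl acetal untouched, masks both hydroxyls for the base and hydride steps.

Step 6
Reactants: 10 6,7-acetonide
Product: 13 auxiliary-free endo lactone (C1 now CH2), via formyl carboxylate 11 (not isolated), via hydroxy carboxylate 12 (not isolated)
Conditions: KOH (3 equiv), NaBH4 (3 equiv), EtOH/H2O (4:1), 0 → 20 °C; then 1 M HCl to pH 3, 0 → 20 °C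
Reagents that add atoms: none
Why: Saponification of the acylal lactone releases (−)-menthol and the C1 aldehyde, which borohydride present from the start should reduce faster than it can enolise toward C8a, and acidification relactonises the cis hydroxy acid (reductive removal of the alkoxy auxiliary from a 5-alkoxybutyrolactone); no stereocentre is formed and C8a is kept.

Step 7
Reactants: 13 auxiliary-free endo lactone
Product: 14 bridge-opened hydroxy lactone (C4a=C5, free C8–OH)
Conditions: LiN(SiMe3)2 (1.3 equiv), THF, −78 → −40 °C; aq. NH4Cl at −40 °C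
Reagents that add atoms: none
Why: E1cB fragmentation of a 7-oxanorbornane carboxylate: the lactone enolate at C4a expels the strained bridge oxygen from C5, giving C4a=C5 conjugated with C4=O and freeing the C8 alkoxide with its configuration untouched; a small excess of amide base at low temperature should avoid γ-deprotonation at C6.

Step 8
Reactants: 14 bridge-opened hydroxy lactone
Product: 15 unsaturated lactol (both anomers)
Conditions: i-Bu2AlH (2.5 equiv), CH2Cl2, −78 °C; aq. potassium sodium tartrate
Reagents that add atoms: none
Why: Partial reduction of the lactone by i-Bu2AlH at −78 °C stops at the aluminium hemiacetal and should deliver the lactol by 1,2-addition to the conjugated carbonyl; the free C8 hydroxyl only consumes one equivalent of hydride.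

Step 9
Reactants: 15 unsaturated lactol
Product: 16 terminal enyne diol acetonide
Conditions: dimethyl (1-diazo-2-oxopropyl)phosphonate (2 equiv), K2CO3 (3 equiv), MeOH, 0 → 20 °C
Reagents that add atoms: dimethyl (1-diazo-2-oxopropyl)phosphonate CC(=O)C(=[N+]=[N-])P(=O)(OC)OC
Why: Ohira–Bestmann (Seyferth–Gilbert) homologation of a lactol: carbonate opens the lactol to the C4 enal, the diazomethylphosphonate anion formed in the flask adds and eliminates phosphate, and the diazoalkene loses N2 with 1,2-hydrogen shift to give the terminal enyne (new carbon = C3) while the C1 hydroxyl is set free; the α,β-disubstituted, ring-embedded enal should resist competing methanol addition.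

Step 10
Reactants: 16 terminal enyne diol acetonide
Product: 17 enyne tetraol
Conditions: AcOH/H2O (4:1), 40 °C
Reagents that add atoms: none
Why: Mild aqueous acid hydrolysis of the isopropylidene ketal cleaves at the ketal carbon and not at the allylic C6–O bond (as in the deprotection of shikimate acetonides), and it is done before the more acid-sensitive dienyne is built.

Step 11
Reactants: 18 (S)-2-methylbutan-1-ol
Product: 20 ethyl (2E,4S)-2,4-dimethylhex-2-enoate, via (S)-2-methylbutanal 19 (not isolated)
Conditions: TEMPO (10 mol%), PhI(OAc)2 (1.1 equiv), CH2Cl2, 20 °C; then Ph3P=C(CH3)CO2Et (1.3 equiv), 20 → 40 °C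
Reagents that add atoms: ethyl 2-(triphenylphosphoranylidene)propanoate CCOC(=O)C(C)=P(c1ccccc1)(c1ccccc1)c1ccccc1
Why: Oxoammonium oxidation gives the volatile, configurationally labile aldehyde, which is trapped in the same flask by the stabilised ylide in an E-selective Wittig reaction before it can racemise; the stereocentre comes unchanged from the chiral pool.

Step 12
Reactants: 20 ethyl (2E,4S)-2,4-dimethylhex-2-enoate
Product: 21 (2E,4S)-2,4-dimethylhex-2-en-1-ol
Conditions: i-Bu2AlH (2.2 equiv), CH2Cl2, −78 °C; aq. potassium sodium tartrate
Reagents that add atoms: none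
Why: i-Bu2AlH reduces the conjugated ester in a 1,2 sense to the allylic alcohol without changing the alkene geometry.

Step 13
Reactants: 21 (2E,4S)-2,4-dimethylhex-2-en-1-ol
Product: 22 (2E,4S)-2,4-dimethylhex-2-enal
Conditions: MnO2 (15 equiv), CH2Cl2, 20 °C
Reagents that add atoms: none
Why: MnO2 oxidises the allylic alcohol to the enal under neutral heterogeneous conditions, so neither E/Z isomerisation nor epimerisation at C4 is expected.

Step 14
Reactants: 22 (2E,4S)-2,4-dimethylhex-2-enal
Product: 23 (1E,3E,5S)-1-iodo-3,5-dimethylhepta-1,3-diene
Conditions: CrCl2 (6 equiv), CHI3 (2 equiv), THF/dioxane, 0 → 20 °C, dark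
Reagents that add atoms: iodoform IC(I)I
Why: Takai olefination: the geminal dichromium species formed from CHI3 and divalent chromium adds to the aldehyde and eliminates to give the (E)-vinyl iodide, leaving the trisubstituted alkene untouched.

Step 15
Reactants: 17 enyne tetraol; 23 (1E,3E,5S)-1-iodo-3,5-dimethylhepta-1,3-diene
Product: 24 dienyne tetraol
Conditions: Pd(PPh3)4 (5 mol%), CuI (10 mol%), i-Pr2NH/THF (1:3, degassed), 20 °C
Reagents that add atoms: none
Why: Sonogashira coupling (oxidative addition of zerovalent palladium into the C–I bond, copper acetylide transmetalation, reductive elimination) forms C3–C1' with retention of the iodide geometry; free hydroxyls are tolerated and room temperature should prevent premature cyclisation of the alkynol.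

Step 16
Reactants: 24 dienyne tetraol
Product: 25 ynenone triol
Conditions: MnO2 (20 equiv), CH2Cl2, 0 → 20 °C
Reagents that add atoms: none
Why: MnO2 should oxidise only the allylic C6 hydroxyl (the primary C1–OH and secondary C8–OH are not allylic and C7–OH is tertiary), giving the ynenone that polarises C3 for ring closure.

Step 17
Reactants: 25 ynenone triol
Product: 26 bicyclic 7,8-diol (8-deacetyl target)
Conditions: AuCl(PPh3) (5 mol%), AgOTf (5 mol%), CH2Cl2, 0 → 20 °C
Reagents that add atoms: none
Why: Gold-catalysed 6-endo-dig hydroalkoxylation: the alkyne π-complex of monovalent gold is attacked by the C1 hydroxyl at C3, the terminus made electrophilic by the C6 enone and stabilised by the dienyl group, and protodeauration gives the vinylogous ester of ring A; 5-exo attack at C4 is electronically disfavoured and the C8 hydroxyl could only close a bridged anti-Bredt ring.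

Step 18
Reactants: 26 bicyclic 7,8-diol
Product: 27 target acetate
Conditions: Ac2O (1.5 equiv), pyridine, DMAP (5 mol%), CH2Cl2, 0 °C
Reagents that add atoms: acetic anhydride CC(=O)OC(C)=O
Why: DMAP-catalysed acylation distinguishes the secondary C8 hydroxyl from the tertiary, ketone-flanked C7 hydroxyl, and the weakly basic medium at 0 °C should not enolise the dienone toward C8a.

## Compound list

1 | furfural (furan-2-carbaldehyde) | O=Cc1ccco1 | starting material
2 | furfural endoperoxide, 2,3,7-trioxabicyclo[2.2.1]hept-5-ene-1-carbaldehyde (racemic) | O=CC12OOC(C=C1)O2 | intermediate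
3 | 5-hydroxyfuran-2(5H)-one (racemic) | O=C1OC(O)C=C1 | intermediate
4 | (−)-menthol, (1R,2S,5R)-2-isopropyl-5-methylcyclohexan-1-ol | C[C@@H]1CC[C@H]([C@@H](C1)O)C(C)C | starting material
5 | (5S)-5-[(1R,2S,5R)-menthyloxy]furan-2(5H)-one | O=C1O[C@H](O[C@@H]2C[C@H](C)CC[C@H]2C(C)C)C=C1 | intermediate
6 | (5R)-5-[(1R,2S,5R)-menthyloxy]furan-2(5H)-one | O=C1O[C@@H](O[C@@H]2C[C@H](C)CC[C@H]2C(C)C)C=C1 | intermediate
7 | 3-methylfuran | Cc1ccoc1 | starting material
8 | endo cycloadduct, (3R,3aS,4R,7R,7aR)-3-[(1R,2S,5R)-menthyloxy]-5-methyl-3a,4,7,7a-tetrahydro-4,7-epoxyisobenzofuran-1(3H)-one; lactone C4(=O)–O–C1H(O-menthyl) endo-fused at C4a–C8a, C5–O–C8 bridge, C6=C7 with methyl on C7 | O=C1O[C@@H](O[C@@H]4C[C@H](C)CC[C@H]4C(C)C)[C@H]2[C@@H]1[C@H]3C=C(C)[C@@H]2O3 | intermediate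
9 | exo,exo-diol of 8: C6–OH and C7–OH both syn to the oxygen bridge, 7-methyl endo, other centres as in 8 | O=C1O[C@@H](O[C@@H]4C[C@H](C)CC[C@H]4C(C)C)[C@H]2[C@@H]1[C@H]3[C@H](O)[C@](C)(O)[C@@H]2O3 | intermediate
10 | 6,7-O-isopropylidene derivative (acetonide) of 9 | O=C1O[C@@H](O[C@@H]4C[C@H](C)CC[C@H]4C(C)C)[C@H]2[C@@H]1[C@H]3[C@@H]5OC(C)(C)O[C@]5(C)[C@@H]2O3 | intermediate
11 | potassium salt of the ring-opened formyl acid: C4 carboxylate on C4a and C1 aldehyde on C8a, both endo; bridge and acetonide as in 10 | O=C[C@H]1[C@@H](C([O-])=O)[C@H]2[C@@H]3OC(C)(C)O[C@]3(C)[C@@H]1O2.[K+] | intermediate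
12 | potassium salt of the hydroxy acid: as 11 with C1 reduced to CH2OH | OC[C@H]1[C@@H](C([O-])=O)[C@H]2[C@@H]3OC(C)(C)O[C@]3(C)[C@@H]1O2.[K+] | intermediate
13 | endo γ-lactone C4(=O)–O–C1H2 fused at C4a–C8a of the 5,8-oxygen-bridged ring B with 6,7-acetonide (10 without the menthyloxy group) | O=C1OC[C@H]2[C@@H]1[C@H]3[C@@H]4OC(C)(C)O[C@]4(C)[C@@H]2O3 | intermediate
14 | bridge-opened hydroxy lactone: α-alkylidene γ-lactone with C4a=C5, free C8–OH cis to the 6,7-acetonide oxygens and trans to the C8a–C1 bond | O=C1OC[C@H]2C1=C[C@@H]3OC(C)(C)O[C@]3(C)[C@@H]2O | intermediate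
15 | lactol of 14 (C4 hemiacetal, both anomers) | OC1OC[C@H]2C1=C[C@@H]3OC(C)(C)O[C@]3(C)[C@@H]2O | intermediate
16 | enyne diol acetonide: cyclohexene C4a=C5 with ethynyl (C4≡C3H) on C4a, CH2OH on C8a, OH on C8, 6,7-acetonide; configuration as in 14 | C#CC1=C[C@@H]2OC(C)(C)O[C@]2(C)[C@H](O)[C@H]1CO | intermediate
17 | enyne tetraol: 16 without the acetonide; hydroxyls on C6, C7 and C8 all cis, CH2OH on C8a trans to them | C#CC1=C[C@H](O)[C@](C)(O)[C@H](O)[C@H]1CO | intermediate
18 | (S)-2-methylbutan-1-ol | CC[C@H](C)CO | starting material
19 | (S)-2-methylbutanal | CC[C@H](C)C=O | intermediate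
20 | ethyl (2E,4S)-2,4-dimethylhex-2-enoate | CC[C@H](C)/C=C(\C)C(=O)OCC | intermediate
21 | (2E,4S)-2,4-dimethylhex-2-en-1-ol | CC[C@H](C)/C=C(\C)CO | intermediate
22 | (2E,4S)-2,4-dimethylhex-2-enal | CC[C@H](C)/C=C(\C)C=O | intermediate
23 | (1E,3E,5S)-1-iodo-3,5-dimethylhepta-1,3-diene | CC[C@H](C)/C=C(C)/C=C/I | intermediate
24 | dienyne tetraol: 17 carrying on C3 the (1E,3E,5S)-3,5-dimethylhepta-1,3-dienyl group | CC[C@H](C)/C=C(C)/C=C/C#CC1=C[C@H](O)[C@](C)(O)[C@H](O)[C@H]1CO | intermediate
25 | ynenone triol: 24 with C6 oxidised to the ketone | CC[C@H](C)/C=C(C)/C=C/C#CC1=CC(=O)[C@](C)(O)[C@H](O)[C@H]1CO | intermediate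
26 | (7R,8R,8aR)-3-[(1E,3E,5S)-3,5-dimethylhepta-1,3-dien-1-yl]-7,8-dihydroxy-7-methyl-8,8a-dihydro-1H-isochromen-6(7H)-one | CC[C@H](C)/C=C(C)/C=C/C1=CC2=CC(=O)[C@](C)(O)[C@H](O)[C@H]2CO1 | intermediate
27 | (7R,8R,8aR)-3-[(1E,3E,5S)-3,5-dimethylhepta-1,3-dien-1-yl]-7-hydroxy-7-methyl-6-oxo-6,7,8,8a-tetrahydro-1H-isochromen-8-yl acetate | CC[C@H](C)/C=C(C)/C=C/C1=CC2=CC(=O)[C@](C)(O)[C@H](OC(C)=O)[C@H]2CO1 | target

## Step count and risks

Total step count: 18. Longest linear sequence: 14 steps (steps 1–10 and 15–18, from furfural); the side-chain branch is steps 11–14.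

The three steps most likely to fail:

**Step 3 (cycloaddition).** The butenolide is a modest dienophile and the furan adduct is reversible, so the step may suffer from slow conversion, cycloreversion on work-up, erosion of endo or regiochemical control, or Lewis-acid-induced conjugate addition of the furan instead of cycloaddition. The fallback keeps the same bond formations but activates the dienophile with a removable α-bromine. It sets out from 6: bromine in CCl4 would add to the double bond to give the trans-3,4-dibromide F1, and triethylamine would remove HBr to leave (5R)-3-bromo-5-(l-menthyloxy)furan-2(5H)-one F2. This lower-LUMO dienophile should add 7 under milder conditions to give the bromo cycloadduct F3 (bromine exo on C4a). Exo dihydroxylation with OsO4 and N-methylmorpholine N-oxide would then give the bromo diol F4. Radical debromination (Bu3SnH, AIBN, toluene, 80 °C), in which only the cis-fused lactone can form, would bring the material back to the route at 9.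

**Step 9 (alkynylation of the unsaturated lactol).** Methoxide may add to the unmasked enal before homologation, giving a homopropargylic ether, or the lactol may open too slowly. The fallback replaces the diazophosphonate chemistry by a Corey–Fuchs sequence. It sets out from 15: the ylide generated from (dibromomethyl)triphenylphosphonium bromide and KOt-Bu in THF would convert the lactol into the 1,1-dibromodiene diol F7. Treatment with n-BuLi (4.5 equiv, THF, −78 °C) would then effect bromine–lithium exchange and rearrangement to the lithium acetylide, which on protonation comes back to the route at 16.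

**Step 6 (reductive removal of the auxiliary).** The transient C1 aldehyde may enolise in the alkaline medium before hydride capture, leading to epimerisation at C8a or β-elimination of the bridge oxygen from C8. The fallback inverts the order of bridge opening and auxiliary removal so that this aldehyde never meets hydroxide. It sets out from 10: LiN(SiMe3)2 (THF, −78 °C) would open the bridge by the same E1cB process to give the bridge-opened menthyloxy lactone F5. Excess i-Bu2AlH (CH2Cl2, −78 → 0 °C) would reduce both the lactone and the liberated aldehyde to the triol F6 with release of menthol. MnO2 would then oxidise only the allylic C4 hydroxyl, and the resulting lactol 15 is oxidised further in the same flask, so the sequence comes back to the route at 14.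

## Further compounds

F1 | step 3 | trans-3,4-dibromo-5-(l-menthyloxy)dihydrofuran-2(3H)-one, drawn as the isomer from bromonium formation anti to the menthyloxy group and opening at C4 | O=C1O[C@@H](O[C@@H]2C[C@H](C)CC[C@H]2C(C)C)[C@@H](Br)[C@@H]1Br
F2 | step 3 | (5R)-3-bromo-5-(l-menthyloxy)furan-2(5H)-one | O=C1O[C@@H](O[C@@H]2C[C@H](C)CC[C@H]2C(C)C)C=C1Br
F3 | step 3 | bromo cycloadduct: 8 with exo bromine on C4a | O=C1O[C@@H](O[C@@H]4C[C@H](C)CC[C@H]4C(C)C)[C@H]2[C@]1(Br)[C@H]3C=C(C)[C@@H]2O3
F4 | step 3 | bromo diol: 9 with exo bromine on C4a | O=C1O[C@@H](O[C@@H]4C[C@H](C)CC[C@H]4C(C)C)[C@H]2[C@]1(Br)[C@H]3[C@H](O)[C@](C)(O)[C@@H]2O3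
F5 | step 6 | bridge-opened menthyloxy lactone: 14 with the (R) menthyl acetal still on C1 | O=C1O[C@@H](O[C@@H]4C[C@H](C)CC[C@H]4C(C)C)[C@H]2C1=C[C@@H]3OC(C)(C)O[C@]3(C)[C@@H]2O
F6 | step 6 | triol: cyclohexene C4a=C5 with CH2OH on C4a and on C8a, OH on C8, 6,7-acetonide | OCC1=C[C@@H]2OC(C)(C)O[C@]2(C)[C@H](O)[C@H]1CO
F7 | step 9 | 1,1-dibromodiene diol: 16 with the ethynyl group replaced by 2,2-dibromovinyl | BrC(Br)=CC1=C[C@@H]2OC(C)(C)O[C@]2(C)[C@H](O)[C@H]1CO
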